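Ring B (C1'–C6') alternates oxygen at C2', C4', C6' with carbon at C1' (bridge CH2), C3' (methyl) and C5' (propanoyl). This is the imprint of a folded linear tetracarbonyl chain. Everything rests on cutting C4'–C5'. The open-chain triketo ester already holds the methyl branch and the ring A benzyl branch. Methoxide closes it: one intramolecular C-acylation forms the bond, closes the six-membered ring, expels methanol and aromatises to the fully substituted triol. The chain is grown on ring A by three enolate couplings without protecting-group steps. Ring A travels as its base-inert trimethyl ether and receives its butanoyl group and free phenols in the last two steps.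

Key step: step 6

Remark: the target has no stereocentre, so the sp3 centres made on the chain are carried as mixtures and vanish later. Ring B locants are C1' (bridge), C2' (OH), C3' (CH3), C4' (OH), C5' (propanoyl), C6' (OH). The nonanoate chain maps as C1 = C4', C2 = C3', C3 = C2', C4 = C1', C5 = C6', C6 = C5'.

Step 1
Reactants: 1 1,3,5-trimethoxy-2-methylbenzene
Product: 3 2,4,6-trimethoxy-3-methylbenzaldehyde, via aryl iminium salt 2 (not isolated)
Conditions: POCl3 (1.2 equiv), DMF, 0 °C → rt; then ice-water
Reagents that add atoms: N,N-dimethylformamide, CN(C)C=O; water, O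
Why: Vilsmeier–Haack formylation; the two free ring carbons of 1 are equivalent and strongly activated, and the iminium group shuts the ring off from a second attack, so one monoaldehyde should form whose CHO carbon becomes the bridge CH2.

Step 2
Reactants: 4 methyl 2-methyl-3-oxobutanoate; 3 2,4,6-trimethoxy-3-methylbenzaldehyde
Product: 6 methyl 5-hydroxy-2-methyl-3-oxo-5-(2,4,6-trimethoxy-3-methylphenyl)pentanoate (diastereomer mixture), via dilithium dianion 5 (not isolated)
Conditions: 4 (1.2 equiv), LiN(iPr)2 (2.5 equiv), THF, 0 °C; then 3, −78 °C; AcOH, −78 °C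
Reagents that add atoms: none
Why: Aldol addition of a β-keto ester dianion, which reacts only at its more basic terminal carbon; the two stereocentres need no control because C5 becomes CH2 in step 3 and C2 becomes aromatic in step 6, and the aldehyde replaces a 2,4,6-trialkoxybenzyl halide that would alkylate its own free ring carbon.

Step 3
Reactants: 6 methyl 5-hydroxy-2-methyl-3-oxo-5-(2,4,6-trimethoxy-3-methylphenyl)pentanoate
Product: 7 methyl 2-methyl-3-oxo-5-(2,4,6-trimethoxy-3-methylphenyl)pentanoate (racemic, epimerisable at C2)
Conditions: Et3SiH (3 equiv), CF3CO2H (5 equiv, added last), CH2Cl2, −20 → 0 °C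
Reagents that add atoms: none
Why: Ionic hydrogenation; the benzylic alcohol ionises easily to a cation stabilised by three methoxy groups, the silane captures it with hydride, and any styryl ketone formed by proton loss returns to the same cation on protonation, while the β-keto ester and aryl ethers are inert.

Step 4
Reactants: 7 methyl 2-methyl-3-oxo-5-(2,4,6-trimethoxy-3-methylphenyl)pentanoate; 8 N-methoxy-N-methylacetamide
Product: 10 methyl 2-methyl-3,5-dioxo-4-[(2,4,6-trimethoxy-3-methylphenyl)methyl]hexanoate (stereoisomer and tautomer mixture), via dilithium dianion 9 (not isolated)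
Conditions: LiN(iPr)2 (2.2 equiv), THF, −78 → 0 °C; then 8 (1.2 equiv), −78 → −20 °C; cold 1 M HCl
Reagents that add atoms: none
Why: γ-Acylation of a β-keto ester dianion with a Weinreb amide, as used for branched 3,5-diketo esters; the adduct does not collapse before the quench, so the acidic product cannot protonate unreacted dianion, and the amide base is too weak to lithiate the ring carbon between the two methoxy groups.

Step 5
Reactants: 10 methyl 2-methyl-3,5-dioxo-4-[(2,4,6-trimethoxy-3-methylphenyl)methyl]hexanoate; 11 N-methoxy-N-methylpropanamide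
Product: 13 methyl 2-methyl-3,5,7-trioxo-4-[(2,4,6-trimethoxy-3-methylphenyl)methyl]nonanoate (stereoisomer and tautomer mixture), via trilithium trianion 12 (not isolated)
Conditions: LiN(iPr)2 (3.3 equiv), THF, −78 → 0 °C; then 11 (1.1 equiv), −78 → −20 °C; cold 0.5 M HCl; used promptly
Reagents that add atoms: none
Why: Terminal acylation of a 3,5-diketo ester trianion; after C2 and C4 are deprotonated the C6 methyl is the only remaining acidic site, its unhindered carbanion is the most reactive centre, and the Weinreb amide again holds the adduct until the quench so that no cyclisation starts in the flask.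

Step 6
Reactants: 13 methyl 2-methyl-3,5,7-trioxo-4-[(2,4,6-trimethoxy-3-methylphenyl)methyl]nonanoate
Product: 15 1-[2,4,6-trihydroxy-3-methyl-5-[(2,4,6-trimethoxy-3-methylphenyl)methyl]phenyl]propan-1-one, via cyclohexanetrione tautomer 14 (not isolated)
Conditions: NaOMe (4 equiv), degassed MeOH, 0 → 40 °C; then cold 1 M HCl
Reagents that add atoms: none
Why: Methoxide deprotonates the C6 methylene (future C5'), the most acidic carbon because it lies between the C5 and C7 ketones, and this enolate adds to the C1 ester carbonyl (future C4'); collapse of the adduct expels methoxide to give trione 14, which enolises at once to the aromatic triol and is stored as its phenoxide, so the sequence is pulled forward. The closest known reaction type is the base-induced Claisen (Dieckmann-type) cyclisation of 3,5,7-triketo esters to acylphloroglucinols. Ring B closes in a favoured 6-exo-trig mode at the ester C=O, with the nucleophile reacting through its exocyclic C6=C7 enolate (enolexo). No stereocentre is formed, and the C2 and C4 centres of 13 disappear on aromatisation. C-acylation has to win over three other channels: aldol attack of C2 on the C7 ketone makes a quaternary carbon that cannot aromatise and so stays reversible, lactonisation through the C5 enolate oxygen gives a 4-hydroxy-2-pyranone that methoxide can reopen, and retro-Claisen cleavage is slowed because the ketones are tied up as enolates, which leaves it as the main residual risk. Matching NaOMe to the methyl ester rules out the saponification and decarboxylation that hydroxide would bring, and the methyl ethers stop ring A from leaving as an enolate, so the new diarylmethane cannot scramble in base.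

Step 7
Reactants: 15 1-[2,4,6-trihydroxy-3-methyl-5-[(2,4,6-trimethoxy-3-methylphenyl)methyl]phenyl]propan-1-one; 16 butanoyl chloride
Product: 17 1-[2,4,6-trimethoxy-3-methyl-5-[(2,4,6-trihydroxy-3-methyl-5-propanoylphenyl)methyl]phenyl]butan-1-one
Conditions: 16 (1.3 equiv), SnCl4 (2.5 equiv), CH2Cl2, −20 → 0 °C; then ice-water
Reagents that add atoms: none
Why: Friedel–Crafts acylation; the only unsubstituted ring carbon in the molecule sits on ring A between two methoxy groups and is activated as in 1,3,5-trimethoxybenzene, while ring B is fully substituted and its phenols are hindered or hydrogen-bonded, so a mild Lewis acid at low temperature should give C-acylation without ether cleavage or bridge scission.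

Step 8
Reactants: 17 1-[2,4,6-trimethoxy-3-methyl-5-[(2,4,6-trihydroxy-3-methyl-5-propanoylphenyl)methyl]phenyl]butan-1-one
Product: 18 1-[2,4,6-trihydroxy-3-methyl-5-[(2,4,6-trihydroxy-3-methyl-5-propanoylphenyl)methyl]phenyl]butan-1-one (target)
Conditions: BBr3 (9 equiv), CH2Cl2, −78 °C → rt; then ice-water
Reagents that add atoms: none
Why: Lewis-acid cleavage of aryl methyl ethers; two methoxy groups are ortho to the new ketone and cleave with chelation help, the third is twisted out of plane by its two neighbours and is therefore basic, and both rings are now acyl-deactivated, so the bridge should resist ipso protonation.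

Compound list
1 | 1,3,5-trimethoxy-2-methylbenzene | COc1cc(OC)c(C)c(OC)c1 | starting material
2 | dimethyl[(2,4,6-trimethoxy-3-methylphenyl)methylidene]ammonium dichlorophosphate | C[N+](C)=Cc1c(OC)cc(OC)c(C)c1OC.[O-]P(=O)(Cl)Cl | intermediate
3 | 2,4,6-trimethoxy-3-methylbenzaldehyde | O=Cc1c(OC)cc(OC)c(C)c1OC | intermediate
4 | methyl 2-methyl-3-oxobutanoate | COC(=O)C(C)C(C)=O | starting material
5 | dilithium dianion of 4 | [Li+].[Li+].C=C([O-])C(C)=C([O-])OC | intermediate
6 | methyl 5-hydroxy-2-methyl-3-oxo-5-(2,4,6-trimethoxy-3-methylphenyl)pentanoate (diastereomer mixture) | COC(=O)C(C)C(=O)CC(O)c1c(OC)cc(OC)c(C)c1OC | intermediate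
7 | methyl 2-methyl-3-oxo-5-(2,4,6-trimethoxy-3-methylphenyl)pentanoate (racemic) | COC(=O)C(C)C(=O)CCc1c(OC)cc(OC)c(C)c1OC | intermediate
8 | N-methoxy-N-methylacetamide | CON(C)C(C)=O | starting material
9 | dilithium dianion of 7 | [Li+].[Li+].COC([O-])=C(C)C([O-])=CCc1c(OC)cc(OC)c(C)c1OC | intermediate
10 | methyl 2-methyl-3,5-dioxo-4-[(2,4,6-trimethoxy-3-methylphenyl)methyl]hexanoate (stereoisomer mixture) | COC(=O)C(C)C(=O)C(Cc1c(OC)cc(OC)c(C)c1OC)C(C)=O | intermediate
11 | N-methoxy-N-methylpropanamide | CCC(=O)N(C)OC | starting material
12 | trilithium trianion of 10 | [Li+].[Li+].[Li+].COC([O-])=C(C)C([O-])=C(Cc1c(OC)cc(OC)c(C)c1OC)C([O-])=C | intermediate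
13 | methyl 2-methyl-3,5,7-trioxo-4-[(2,4,6-trimethoxy-3-methylphenyl)methyl]nonanoate (stereoisomer mixture) | CCC(=O)CC(=O)C(Cc1c(OC)cc(OC)c(C)c1OC)C(=O)C(C)C(=O)OC | intermediate
14 | 2-methyl-4-propanoyl-6-[(2,4,6-trimethoxy-3-methylphenyl)methyl]cyclohexane-1,3,5-trione | CCC(=O)C1C(=O)C(C)C(=O)C(Cc2c(OC)cc(OC)c(C)c2OC)C1=O | intermediate
15 | 1-[2,4,6-trihydroxy-3-methyl-5-[(2,4,6-trimethoxy-3-methylphenyl)methyl]phenyl]propan-1-one | CCC(=O)c1c(O)c(C)c(O)c(Cc2c(OC)cc(OC)c(C)c2OC)c1O | intermediate
16 | butanoyl chloride | CCCC(=O)Cl | starting material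
17 | 1-[2,4,6-trimethoxy-3-methyl-5-[(2,4,6-trihydroxy-3-methyl-5-propanoylphenyl)methyl]phenyl]butan-1-one | CCCC(=O)c1c(OC)c(C)c(OC)c(Cc2c(O)c(C)c(O)c(C(=O)CC)c2O)c1OC | intermediate
18 | 1-[2,4,6-trihydroxy-3-methyl-5-[(2,4,6-trihydroxy-3-methyl-5-propanoylphenyl)methyl]phenyl]butan-1-one | CCCC(=O)c1c(O)c(C)c(O)c(Cc2c(O)c(C)c(O)c(C(=O)CC)c2O)c1O | target

Total step count: 8. Longest linear sequence: 8 steps (1 → 18).

Steps most likely to fail

Step 6. Ring closure may go through the C5 enolate oxygen instead of carbon C6, or methoxide may fragment the doubly branched chain before it closes. The fallback takes ring B from an aromatic building block and makes the bridge by quinone methide arylation. Commercial 2-methylbenzene-1,3,5-triol is C-acylated with propanoyl chloride and AlCl3 to give 1-(2,4,6-trihydroxy-3-methylphenyl)propan-1-one F1. A Mannich reaction with dimethylmethylideneammonium iodide at its only free ring carbon gives 1-[3-[(dimethylamino)methyl]-2,4,6-trihydroxy-5-methylphenyl]propan-1-one F2. Heating F2 with an excess of 1 in toluene containing AcOH expels the amine, and the ortho-quinone methide has no free ring B carbon to attack. It should therefore be intercepted by the electron-rich arene 1 in a Friedel–Crafts-type addition. This fallback sets out from 1 and comes back to the route at 15.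

Step 5. The third deprotonation may stay incomplete, or proton transfer between the trianion and the amide may outrun addition, so that 10 is returned or reacts at the wrong site. The fallback avoids any trianion by delivering C5–C9 in one masked piece. Methyl 3-oxopentanoate is ketalised with ethane-1,2-diol (p-TsOH, toluene, water removal) to give methyl 2-(2-ethyl-1,3-dioxolan-2-yl)acetate F3. Dianion 9, made from 7 with one extra equivalent of LiN(iPr)2 to absorb the acidic product proton, is acylated by F3. This gives methyl 6-(2-ethyl-1,3-dioxolan-2-yl)-2-methyl-3,5-dioxo-4-[(2,4,6-trimethoxy-3-methylphenyl)methyl]hexanoate F4. Brief treatment with dilute aqueous HCl in THF at rt removes the ketal. This fallback sets out from 7 and comes back to the route at 13.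

Step 7. The ring B phenols may be esterified, or ipso protonation of the still unacylated ring A may cleave or scramble the methylene bridge. The fallback masks ring B first, which also makes its benzylic cation a much poorer leaving fragment. Treating 15 with Ac2O, pyridine and DMAP gives 2-methyl-4-propanoyl-6-[(2,4,6-trimethoxy-3-methylphenyl)methyl]benzene-1,3,5-triyl triacetate F5. Friedel–Crafts butanoylation with 16 and SnCl4 then gives 2-[(3-butanoyl-2,4,6-trimethoxy-5-methylphenyl)methyl]-4-methyl-6-propanoylbenzene-1,3,5-triyl triacetate F6. Methanolysis with K2CO3 in MeOH at 0 °C frees the three phenols. This fallback sets out from 15 and comes back to the route at 17.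

Further compounds
F1 | step 6 | 1-(2,4,6-trihydroxy-3-methylphenyl)propan-1-one | CCC(=O)c1c(O)cc(O)c(C)c1O
F2 | step 6 | 1-[3-[(dimethylamino)methyl]-2,4,6-trihydroxy-5-methylphenyl]propan-1-one | CCC(=O)c1c(O)c(C)c(O)c(CN(C)C)c1O
F3 | step 5 | methyl 2-(2-ethyl-1,3-dioxolan-2-yl)acetate | CCC1(CC(=O)OC)OCCO1
F4 | step 5 | methyl 6-(2-ethyl-1,3-dioxolan-2-yl)-2-methyl-3,5-dioxo-4-[(2,4,6-trimethoxy-3-methylphenyl)methyl]hexanoate | CCC1(CC(=O)C(Cc2c(OC)cc(OC)c(C)c2OC)C(=O)C(C)C(=O)OC)OCCO1
F5 | step 7 | 2-methyl-4-propanoyl-6-[(2,4,6-trimethoxy-3-methylphenyl)methyl]benzene-1,3,5-triyl triacetate | CCC(=O)c1c(OC(C)=O)c(C)c(OC(C)=O)c(Cc2c(OC)cc(OC)c(C)c2OC)c1OC(C)=O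
F6 | step 7 | 2-[(3-butanoyl-2,4,6-trimethoxy-5-methylphenyl)methyl]-4-methyl-6-propanoylbenzene-1,3,5-triyl triacetate | CCCC(=O)c1c(OC)c(C)c(OC)c(Cc2c(OC(C)=O)c(C)c(OC(C)=O)c(C(=O)CC)c2OC(C)=O)c1OC
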